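At 2.50 d, a gap of 3.7 percentage points in starting material separates Sunday's run from Monday's run, and that gap is what 0.800 equiv more scavenger shows. On this scale, equal residues in the two runs are the zero.

in all of them: starting material 0.20 M; initiator 5 mol%

| charge | reagent | scavenger | remark | time |
|---|---|---|---|---|
| Monday's | 1 equiv | 1.1 equiv | run made earlier |  |
| Wednesday's | 1 equiv | 1.3 equiv | run made earlier |  |
| Sunday's | 1 equiv | 1.9 equiv | run made earlier |  |
| north-east | 1.00 equiv | 1.00 equiv |  | 5.0 d |
| south-east | 1.00 equiv | 2.00 equiv |  | 5.0 d |

| run | time / d | starting material / % | target / % |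
|---|---|---|---|
| Monday's | 0.208 | 68.6 | 16.5 |
| Monday's | 0.500 | 38.6 | 34.6 |
| Monday's | 1.04 | 21.5 | 50.3 |
| Monday's | 2.50 | 13.6 | 72.4 |
| Wednesday's | 0.333 | 54.8 | 23.0 |
| Wednesday's | 0.833 | 25.6 | 48.3 |
| Wednesday's | 1.67 | 19.0 | 64.9 |
| Wednesday's | 2.50 | 16.9 | 72.3 |
| Sunday's | 0.625 | 34.3 | 40.0 |
| Sunday's | 1.25 | 24.8 | 56.1 |
| Sunday's | 2.08 | 19.9 | 69.6 |
| Sunday's | 2.50 | 17.3 | 74.7 |

(standard deviation of a reading: 1 percentage point)

- part of the starting material that has reacted at the end, north-east
- part of the starting material that has reacted at the end, south-east
- what raising the equivalents of scavenger from its lowest to its highest value here does to the part of the starting material that has reacted (changes below 5 percentage points count as none) (no change / it falls / it rises)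

- what has gone from starting material into another species counts as reacted, even if it can come back

Scavenger comes first. Stretched over the span from 1.00 equiv to 2.00 equiv, the gap, still at 2.50 d, becomes

span = gap × (span of the flasks / span of the runs) = 4.6 points

Time comes next. The late fall of starting material, reckoned as pseudo-first-order, gives the tail rate, the first-order constant between two late readings of one run:

Sunday's run, from 1.25 d to 2.50 d: 0.288 d⁻¹, a half-life of 2.41 d

Monday's run, from 1.04 d to 2.50 d: 0.314 d⁻¹

Carrying each run's last residue on to 5.0 d gives the reacted part:

near north-east, from Monday's run: 93.8%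

near south-east, from Sunday's run: 91.6%

The difference of 2.2 points is smaller than the 5 points that counts as a change, so this reckoning says no change.

The forecast stands lower, at 92% for north-east and 90% for south-east, also with no change: “Extrapolating to 5 d halves the remaining starting material”.

The flask gives 91.8% in north-east and 89.9% in south-east, a change of −1.9 points, which is no change. From the 86.2% reacted in Monday's run at its last reading, without the scatter, scavenger moved by itself to south-east's charge gives 82.0%, time by itself gives 91.1%, and both give 89.9%.

    reagent + first chain carrier ⇌ target + second chain carrier (K = 2.70, k = 1.50 × 10⁶ M⁻¹ h⁻¹)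
    initiator → 2 initiating radical (k = 0.00140 h⁻¹)
    starting material + second chain carrier → released group + first chain carrier (k = 1.60 × 10⁶ M⁻¹ h⁻¹)
    starting material + released group ⇌ idle adduct, settled at all times (K = 500 M⁻¹)
    scavenger + released group → scavenged by-product (k = 6.30 M⁻¹ h⁻¹)
    starting material + initiating radical → capped initiator + first chain carrier (k = 3.10 × 10⁷ M⁻¹ h⁻¹)
    2 first chain carrier → ended chains (k = 6.00 × 10⁶ M⁻¹ s⁻¹)

The neighbouring flask is south-east with 1.2 mol% of initiator instead of 5 mol%. If the tail rate goes with the square root of initiator, as for chains that start from initiator and end in pairs, the estimate for the neighbouring flask is 0.141 d⁻¹. On that estimate, the neighbouring flask's clock lags south-east's by 2.55 d. Going back from south-east's 10% over that lag at Sunday's tail rate gives an estimate of 21.1% of starting material. The neighbouring flask holds 21% of its starting material unbound at the end, with 79.1% reacted.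

The numbers in the tables come from a simulation from invented constants; scatter was added.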